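The route rests on disconnecting C6–C7 (briarane numbering), the bond that joins the Z-configured C5=C6 alkene to the lactone carbinol C7 in the ten-membered ring (C1–C10). An intramolecular Nozaki–Hiyama–Kishi reaction between a Z-alkenyl iodide (C6) and a C7 aldehyde closes this ring and sets C7 in one operation. It exploits the adjacent oxygen-bearing quaternary C8 (polar Felkin–Anh control) and the 1,4-relation of the new C7 hydroxyl to C19, which then closes the γ-lactone (O–C7–C8–C17–C19). The precursor is ring A, a cyclohexene from an endo Diels–Alder reaction, carrying a C2–C6 iodoalkene arm on C1 and a C9–C8(OH)(CHO)–C17–C19 arm on C10.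

Key step: step 23

Remark on numbering and one catalyst: C1 is the quaternary ring carbon (CH3-15); C2 CH(OAc); C3, C4 CH2; C5(CH3-16)=C6; C7 lactone O–CH; C8 C(OH); C9 CH(OAc); C10, C11 (CH3-20), C12 (O-butanoate), C13=C14 complete ring A; C17 bears CH3-18; C19 is the lactone carbonyl. TBS = tert-butyldimethylsilyl, TES = triethylsilyl, TBDPS = tert-butyldiphenylsilyl. The prolinol-derived oxazaborolidinium cation of step 3 is taken as whichever enantiomer leads to the drawn adduct.

Step 1
Reactants: 1 (E)-pent-3-en-2-one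
Product: 2 (E)-2-(TBS-oxy)penta-1,3-diene
Conditions: TBSOTf, Et3N, Et2O, 0 °C
Reagents that add atoms: tert-butyldimethylsilyl triflate CC(C)(C)[Si](C)(C)OS(=O)(=O)C(F)(F)F
Why: Soft enolisation (silyl enol ether formation) removes a proton from the acetyl methyl group and should give the cross-conjugated 2-silyloxy diene with the E-propenyl unit untouched.

Step 2
Reactants: 3 ethyl tiglate
Product: 4 ethyl (E)-2-methyl-4-oxobut-2-enoate
Conditions: SeO2, 1,4-dioxane, reflux
Reagents that add atoms: selenium dioxide O=[Se]=O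
Why: Riley allylic oxidation (ene reaction at the α-carbon, then [2,3]-shift) should oxidise the γ-methyl group to the aldehyde and return the E-alkene.

Step 3
Reactants: 2 (E)-2-(TBS-oxy)penta-1,3-diene; 4 ethyl (E)-2-methyl-4-oxobut-2-enoate
Product: 5 ring A cycloadduct, ethyl (1S,5S,6S)-3-(TBS-oxy)-6-formyl-1,5-dimethylcyclohex-3-ene-1-carboxylate
Conditions: 3,3-diphenyl-1-(2-methylphenyl)tetrahydro-1H,3H-pyrrolo[1,2-c][1,3,2]oxazaborole·HNTf2 (20 mol %, enantiomer giving (1S,5S,6S)-5), CH2Cl2, −78 °C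
Reagents that add atoms: none
Why: In this catalytic enantioselective Diels–Alder reaction the boron Lewis acid binds the formyl group, so the CH2 terminus next to the siloxy carbon bonds to the β-carbon (C1) and the methyl-bearing terminus to the α-carbon (C10); the E-dienophile fixes ester trans to formyl, the endo-formyl transition state puts CH3-20 cis to the formyl group, and the catalyst shields one enal face, which sets C1, C10 and C11 together.

Step 4
Reactants: 6 methyl (S)-3-hydroxy-2-methylpropanoate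
Product: 7 methyl (S)-3-(TBDPS-oxy)-2-methylpropanoate
Conditions: TBDPSCl, imidazole, DMF, rt
Reagents that add atoms: tert-butyldiphenylsilyl chloride CC(C)(C)[Si](Cl)(c1ccccc1)c1ccccc1
Why: Silylation of the primary alcohol gives a robust ether that should survive every base and hydride step up to step 24; the stereocentre (future C17) is not touched.

Step 5
Reactants: 7 methyl (S)-3-(TBDPS-oxy)-2-methylpropanoate
Product: 8 (S)-3-(TBDPS-oxy)-2-methylpropanal
Conditions: iBu2AlH, CH2Cl2, −78 °C; Rochelle salt work-up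
Reagents that add atoms: none
Why: Partial ester reduction: the tetrahedral aluminium hemiacetal is stable at −78 °C and should release the aldehyde only on work-up, without epimerisation.

Step 6
Reactants: 8 (S)-3-(TBDPS-oxy)-2-methylpropanal
Product: 9 (R)-4-(TBDPS-oxy)-3-methylbut-1-yne
Conditions: dimethyl (1-diazo-2-oxopropyl)phosphonate, K2CO3, MeOH, 0 °C to rt
Reagents that add atoms: dimethyl (1-diazo-2-oxopropyl)phosphonate COP(=O)(OC)C(=[N+]=[N-])C(C)=O
Why: Seyferth–Gilbert homologation in its Ohira–Bestmann form should convert the aldehyde into the terminal alkyne under conditions mild enough to keep the α-stereocentre (the descriptor changes only through priorities).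

Step 7
Reactants: 9 (R)-4-(TBDPS-oxy)-3-methylbut-1-yne
Product: 11 (S)-4-(TBDPS-oxy)-2-iodo-3-methylbut-1-ene, via alkenylborane 10 (not isolated)
Conditions: B-iodo-9-BBN, pentane, −20 to 0 °C; then AcOH
Reagents that add atoms: B-iodo-9-borabicyclo[3.3.1]nonane IB1C2CCCC1CCC2
Why: Haloboration adds B–I syn and Markovnikov (iodine to the internal carbon), and protodeboronation with acetic acid should leave the 2-iodo-1-alkene.

Step 8
Reactants: 5 ring A cycloadduct; 11 (S)-4-(TBDPS-oxy)-2-iodo-3-methylbut-1-ene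
Product: 12 C9 allylic alcohol
Conditions: CrCl2 (4 equiv), NiCl2 (2 mol %), DMF, rt
Reagents that add atoms: none
Why: In this intermolecular Nozaki–Hiyama–Kishi coupling the alkenylchromium reagent should add only to the aldehyde (ester and silyl enol ether inert), and Felkin–Anh attack anti to the C10–C1 bond (quaternary C1 as the large group, past H-10) sets C9 as in the target.

Step 9
Reactants: 12 C9 allylic alcohol
Product: 13 C9 TES ether
Conditions: TESOTf, 2,6-lutidine, CH2Cl2, −78 °C
Reagents that add atoms: triethylsilyl triflate CC[Si](CC)(CC)OS(=O)(=O)C(F)(F)F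
Why: Silyl triflate silylation should protect the hindered secondary alcohol for the base and organometallic steps 11 to 17 and can later be removed in the presence of the TBDPS ether.

Step 10
Reactants: 13 C9 TES ether
Product: 15 C13 ketone bearing C12 O-TBS, via silyloxy epoxide 14 (not isolated)
Conditions: mCPBA, NaHCO3, CH2Cl2, −20 °C
Reagents that add atoms: 3-chloroperoxybenzoic acid OOC(=O)c1cccc(Cl)c1
Why: Rubottom oxidation: the peracid should attack the electron-rich silyl enol ether (much faster than the crowded 1,1-disubstituted alkene) on the face opposite CH3-15, the C10 side chain and CH3-20, and silyl migration to the new oxygen gives the α-silyloxy ketone with C12–O trans to CH3-20.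

Step 11
Reactants: 15 C13 ketone bearing C12 O-TBS
Product: 17 C13 enol triflate, via potassium enolate 16 (not isolated)
Conditions: KN(SiMe3)2, THF, −78 °C; then PhNTf2
Reagents that add atoms: N-phenylbis(trifluoromethanesulfonimide) FC(F)(F)S(=O)(=O)N(c1ccccc1)S(=O)(=O)C(F)(F)F
Why: Kinetic deprotonation should occur at the C14 methylene, away from the silyloxy-bearing C12, and O-sulfonylation of the enolate gives the C13=C14 enol triflate.

Step 12
Reactants: 17 C13 enol triflate
Product: 18 ring A cyclohexene (C13=C14, C12 O-TBS, C9 O-TES, C1 CO2Et)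
Conditions: Pd(OAc)2, PPh3, HCO2H, Bu3N, DMF, 60 °C
Reagents that add atoms: none
Why: Palladium-catalysed formate reduction (oxidative addition, decarboxylation of the formate, reductive elimination) should replace the triflate by hydrogen and leave the C13=C14 alkene next to the C12 silyl ether.

Step 13
Reactants: 18 ring A cyclohexene
Product: 20 C2 methyl ketone, via enol ether 19 (not isolated)
Conditions: Ti(C5H5)2(CH3)2, toluene, 65 °C; then aqueous oxalic acid, THF, 0 °C
Reagents that add atoms: dimethyltitanocene [CH3-].[CH3-].[Ti+4].c1cc[cH-]c1.c1cc[cH-]c1; water O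
Why: Petasis methylenation should turn the hindered ester on quaternary C1 into its 1-ethoxyvinyl derivative, and mild acid hydrolysis of this enol ether gives the acetyl group (C2, C3).

Step 14
Reactants: 21 prop-2-yn-1-ol
Product: 23 (Z)-3-iodo-2-methylprop-2-en-1-ol, via alkenylmagnesium alkoxide 22 (not isolated)
Conditions: MeMgBr (2.5 equiv), CuI (10 mol %), THF, −10 °C to rt; then I2, −10 °C
Reagents that add atoms: methylmagnesium bromide C[Mg]Br; iodine II
Why: Copper-catalysed anti-carbomagnesiation of the propargylic alkoxide places methyl on C2 and magnesium on C3 cis to the CH2O group (oxygen chelation), and iodinolysis with retention should give the Z-iodoalkene.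

Step 15
Reactants: 23 (Z)-3-iodo-2-methylprop-2-en-1-ol
Product: 24 (Z)-3-bromo-1-iodo-2-methylprop-1-ene
Conditions: CBr4, PPh3, CH2Cl2, 0 °C
Reagents that add atoms: tetrabromomethane BrC(Br)(Br)Br
Why: The Appel reaction substitutes the primary allylic hydroxyl by bromide and should leave the alkene geometry unchanged.

Step 16
Reactants: 20 C2 methyl ketone; 24 (Z)-3-bromo-1-iodo-2-methylprop-1-ene
Product: 26 C2 ketone bearing the C3–C6 iodoalkene arm, via lithium enolate 25 (not isolated)
Conditions: LiN(iPr)2, THF, −78 °C; then 24, DMPU, −78 to −30 °C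
Reagents that add atoms: none
Why: Enolate alkylation: the ketone can enolise only toward its methyl group (C1 is quaternary), and the lithium enolate should displace the allylic bromide to form the C3–C4 bond with the Z-iodoalkene intact.

Step 17
Reactants: 26 C2 ketone bearing the C3–C6 iodoalkene arm
Product: 27 (2R)-C2 alcohol
Conditions: (S)-1-methyl-3,3-diphenyltetrahydro-1H,3H-pyrrolo[1,2-c][1,3,2]oxazaborole (0.5 equiv), BH3·SMe2, THF, −30 °C
Reagents that add atoms: none
Why: Corey–Bakshi–Shibata reduction under reagent control: the tertiary C1 acts as the large and the C3 methylene as the small substituent, so the (S)-catalyst should deliver hydride to give the (R)-carbinol at C2.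

Step 18
Reactants: 27 (2R)-C2 alcohol
Product: 28 C2,C9,C12-triol
Conditions: HF·pyridine, pyridine, THF, 0 °C to rt
Reagents that add atoms: none
Why: Buffered fluoride desilylation should cleave the secondary TES and allylic TBS ethers well before the primary TBDPS ether.

Step 19
Reactants: 28 C2,C9,C12-triol
Product: 29 C12 butanoate
Conditions: (PrCO)2O (1.05 equiv), Et3N, DMAP (5 mol %), CH2Cl2, −40 °C
Reagents that add atoms: butanoic anhydride CCCC(=O)OC(=O)CCC
Why: Kinetically controlled acylation should take the least hindered hydroxyl, the allylic C12–OH flanked by CH(CH3) and an sp2 carbon, because the C2 and C9 carbinols both sit next to fully substituted or doubly branched carbons.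

Step 20
Reactants: 29 C12 butanoate
Product: 30 C12 butanoate C2,C9-diacetate
Conditions: Ac2O, pyridine, DMAP, 40 °C
Reagents that add atoms: acetic anhydride CC(=O)OC(C)=O
Why: DMAP-catalysed acetylation under forcing conditions should esterify the two remaining hindered secondary alcohols.

Step 21
Reactants: 30 C12 butanoate C2,C9-diacetate
Product: 31 C7,C8-diol
Conditions: K2OsO2(OH)4 (2 mol %), N-methylmorpholine N-oxide, acetone/H2O, 0 °C
Reagents that add atoms: N-methylmorpholine N-oxide C[N+]1([O-])CCOCC1; water O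
Why: Upjohn dihydroxylation should select the terminal 1,1-disubstituted alkene (the ring alkene is hindered and deactivated by the allylic ester, the iodoalkene is electron-poor), and osmium adds anti to the bulky C10 substituent with H-9 turned toward C17, which gives the C8 carbinol with O8 anti to O9 along the C7–C10 chain as in the target.

Step 22
Reactants: 31 C7,C8-diol
Product: 32 C7 aldehyde
Conditions: SO3·pyridine, DMSO, iPr2NEt, CH2Cl2, 0 °C
Reagents that add atoms: none
Why: Parikh–Doering oxidation converts the primary alcohol to the aldehyde without glycol cleavage, and the α-carbon (C8) is quaternary, so the α-hydroxy aldehyde cannot enolise.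

Step 23
Reactants: 32 C7 aldehyde
Product: 33 macrocyclic C7 alcohol
Conditions: CrCl2 (10 equiv), NiCl2 (10 mol %), DMSO, rt, 2 mM, slow addition of 32
Reagents that add atoms: none
Why: Zerovalent nickel (formed from NiCl2 by CrCl2) inserts into the C6–I bond with retention of the Z geometry, transmetallation gives an alkenyl species of trivalent chromium, and this adds to the C7 aldehyde, the new C6–C7 bond closing the ten-membered carbocycle (C1–C10). The closest known reaction type is the Nozaki–Hiyama–Kishi macrocyclisation used for nine- to twelve-membered carbocycles. The ring closes in the 10-exo-trig mode, the carbonyl oxygen staying outside the ring. C7 is the only new stereocentre and is controlled by the oxygenated quaternary C8 in a polar Felkin–Anh arrangement: C6 enters anti to the C8–O bond and past the smaller C17 branch while the tether keeps C6 gauche to C9, which gives the C7 configuration needed for the lactone. The step needs chemoselectivity for the aldehyde over three esters (inherent to organochromium reagents), non-chelated addition (strongly coordinating DMSO) and cyclisation over oligomerisation, which should be secured by high dilution, by the turn imposed by the Z-alkene and quaternary C1, and by the trans-disposed C2 and C9 arms on ring A.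

Step 24
Reactants: 33 macrocyclic C7 alcohol
Product: 34 C7,C19-diol
Conditions: Bu4NF, AcOH, THF, rt
Reagents that add atoms: none
Why: Fluoride cleaves the primary TBDPS ether, and the acetic acid buffer should suppress acyl migration from O9 or O2.

Step 25
Reactants: 34 C7,C19-diol
Product: 36 target CNP0211702.1, via lactol 35 (not isolated)
Conditions: Cu(CH3CN)4OTf (5 mol %), 2,2'-bipyridine, TEMPO, N-methylimidazole, CH3CN, air, rt
Reagents that add atoms: none
Why: Copper/nitroxyl aerobic oxidative lactonisation should oxidise only the unhindered primary C19 alcohol; the aldehyde is trapped by the C7 hydroxyl as a five-membered lactol and oxidised on to the γ-lactone, with C17 (from 6) and the free tertiary C8–OH unchanged.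

Compound list
1 | (E)-pent-3-en-2-one | C/C=C/C(C)=O | starting material
2 | (E)-2-(TBS-oxy)penta-1,3-diene | C=C(O[Si](C)(C)C(C)(C)C)/C=C/C | intermediate
3 | ethyl tiglate, ethyl (E)-2-methylbut-2-enoate | CCOC(=O)/C(C)=C/C | starting material
4 | ethyl (E)-2-methyl-4-oxobut-2-enoate | CCOC(=O)/C(C)=C/C=O | intermediate
5 | ring A cycloadduct, ethyl (1S,5S,6S)-3-(TBS-oxy)-6-formyl-1,5-dimethylcyclohex-3-ene-1-carboxylate; formyl (C9) cis to CH3-15 and CH3-20, trans to the ester | C1=C(O[Si](C)(C)C(C)(C)C)C[C@@](C(=O)OCC)(C)[C@H]([C@H]1C)C=O | intermediate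
6 | methyl (S)-3-hydroxy-2-methylpropanoate | COC(=O)[C@@H](C)CO | starting material
7 | methyl (S)-3-(TBDPS-oxy)-2-methylpropanoate | COC(=O)[C@@H](C)CO[Si](c1ccccc1)(c1ccccc1)C(C)(C)C | intermediate
8 | (S)-3-(TBDPS-oxy)-2-methylpropanal | O=C[C@@H](C)CO[Si](c1ccccc1)(c1ccccc1)C(C)(C)C | intermediate
9 | (R)-4-(TBDPS-oxy)-3-methylbut-1-yne | C#C[C@@H](C)CO[Si](c1ccccc1)(c1ccccc1)C(C)(C)C | intermediate
10 | alkenylborane, (Z)-1-(9-borabicyclo[3.3.1]nonan-9-yl)-2-iodo-3-methyl-4-(TBDPS-oxy)but-1-ene | I/C(=C\B1C2CCCC1CCC2)[C@@H](C)CO[Si](c1ccccc1)(c1ccccc1)C(C)(C)C | intermediate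
11 | (S)-4-(TBDPS-oxy)-2-iodo-3-methylbut-1-ene | C=C(I)[C@@H](C)CO[Si](c1ccccc1)(c1ccccc1)C(C)(C)C | intermediate
12 | C9 allylic alcohol: cycloadduct 5 with CHO turned into CH(OH)–C(=CH2)–CH(CH3)–CH2O-TBDPS; C9 and C17 as in the target | C1=C(O[Si](C)(C)C(C)(C)C)C[C@@](C(=O)OCC)(C)[C@H]([C@H]1C)[C@@H](O)C(=C)[C@@H](C)CO[Si](c1ccccc1)(c1ccccc1)C(C)(C)C | intermediate
13 | C9 TES ether of 12 | C1=C(O[Si](C)(C)C(C)(C)C)C[C@@](C(=O)OCC)(C)[C@H]([C@H]1C)[C@@H](O[Si](CC)(CC)CC)C(=C)[C@@H](C)CO[Si](c1ccccc1)(c1ccccc1)C(C)(C)C | intermediate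
14 | silyloxy epoxide: C12,C13-epoxide of 13, oxygen on the face opposite CH3-20, C13 bearing O-TBS | O1[C@@H]2[C@@]1(O[Si](C)(C)C(C)(C)C)C[C@@](C(=O)OCC)(C)[C@H]([C@H]2C)[C@@H](O[Si](CC)(CC)CC)C(=C)[C@@H](C)CO[Si](c1ccccc1)(c1ccccc1)C(C)(C)C | intermediate
15 | C13 ketone bearing C12 O-TBS (O12 trans to CH3-20) | CC(C)(C)[Si](C)(C)O[C@@H]1C(=O)C[C@@](C(=O)OCC)(C)[C@H]([C@H]1C)[C@@H](O[Si](CC)(CC)CC)C(=C)[C@@H](C)CO[Si](c1ccccc1)(c1ccccc1)C(C)(C)C | intermediate
16 | potassium C13(O)=C14 enolate of 15 | [K+].CC(C)(C)[Si](C)(C)O[C@@H]1C([O-])=C[C@@](C(=O)OCC)(C)[C@H]([C@H]1C)[C@@H](O[Si](CC)(CC)CC)C(=C)[C@@H](C)CO[Si](c1ccccc1)(c1ccccc1)C(C)(C)C | intermediate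
17 | C13 enol triflate (C13=C14) | CC(C)(C)[Si](C)(C)O[C@@H]1C(OS(=O)(=O)C(F)(F)F)=C[C@@](C(=O)OCC)(C)[C@H]([C@H]1C)[C@@H](O[Si](CC)(CC)CC)C(=C)[C@@H](C)CO[Si](c1ccccc1)(c1ccccc1)C(C)(C)C | intermediate
18 | ring A cyclohexene: C13=C14, C12 O-TBS, C9 O-TES, ethyl ester on C1 | CC(C)(C)[Si](C)(C)O[C@@H]1C=C[C@@](C(=O)OCC)(C)[C@H]([C@H]1C)[C@@H](O[Si](CC)(CC)CC)C(=C)[C@@H](C)CO[Si](c1ccccc1)(c1ccccc1)C(C)(C)C | intermediate
19 | enol ether: 1-ethoxyvinyl group on C1 | CC(C)(C)[Si](C)(C)O[C@@H]1C=C[C@@](C(=C)OCC)(C)[C@H]([C@H]1C)[C@@H](O[Si](CC)(CC)CC)C(=C)[C@@H](C)CO[Si](c1ccccc1)(c1ccccc1)C(C)(C)C | intermediate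
20 | C2 methyl ketone (acetyl on C1) | CC(C)(C)[Si](C)(C)O[C@@H]1C=C[C@@](C(C)=O)(C)[C@H]([C@H]1C)[C@@H](O[Si](CC)(CC)CC)C(=C)[C@@H](C)CO[Si](c1ccccc1)(c1ccccc1)C(C)(C)C | intermediate
21 | prop-2-yn-1-ol | C#CCO | starting material
22 | alkenylmagnesium alkoxide, bromomagnesium (Z)-3-(bromomagnesio)-2-methylprop-2-en-1-olate | Br[Mg]/C=C(/C)CO[Mg]Br | intermediate
23 | (Z)-3-iodo-2-methylprop-2-en-1-ol | I/C=C(/C)CO | intermediate
24 | (Z)-3-bromo-1-iodo-2-methylprop-1-ene | I/C=C(/C)CBr | intermediate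
25 | lithium enolate of 20 (C2(OLi)=C3H2) | [Li+].CC(C)(C)[Si](C)(C)O[C@@H]1C=C[C@@](C(=C)[O-])(C)[C@H]([C@H]1C)[C@@H](O[Si](CC)(CC)CC)C(=C)[C@@H](C)CO[Si](c1ccccc1)(c1ccccc1)C(C)(C)C | intermediate
26 | C2 ketone bearing the C3–C6 arm, C5(CH3)=C6HI with iodine cis to C4 | CC(C)(C)[Si](C)(C)O[C@@H]1C=C[C@@](C(=O)CC/C(C)=C\I)(C)[C@H]([C@H]1C)[C@@H](O[Si](CC)(CC)CC)C(=C)[C@@H](C)CO[Si](c1ccccc1)(c1ccccc1)C(C)(C)C | intermediate
27 | (2R)-C2 alcohol | CC(C)(C)[Si](C)(C)O[C@@H]1C=C[C@@]([C@H](O)CC/C(C)=C\I)(C)[C@H]([C@H]1C)[C@@H](O[Si](CC)(CC)CC)C(=C)[C@@H](C)CO[Si](c1ccccc1)(c1ccccc1)C(C)(C)C | intermediate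
28 | C2,C9,C12-triol (C19 O-TBDPS kept) | O[C@@H]1C=C[C@@]([C@H](O)CC/C(C)=C\I)(C)[C@H]([C@H]1C)[C@@H](O)C(=C)[C@@H](C)CO[Si](c1ccccc1)(c1ccccc1)C(C)(C)C | intermediate
29 | C12 butanoate (C2 and C9 hydroxyls free) | CCCC(=O)O[C@@H]1C=C[C@@]([C@H](O)CC/C(C)=C\I)(C)[C@H]([C@H]1C)[C@@H](O)C(=C)[C@@H](C)CO[Si](c1ccccc1)(c1ccccc1)C(C)(C)C | intermediate
30 | C12 butanoate C2,C9-diacetate | CCCC(=O)O[C@@H]1C=C[C@@]([C@H](OC(C)=O)CC/C(C)=C\I)(C)[C@H]([C@H]1C)[C@@H](OC(C)=O)C(=C)[C@@H](C)CO[Si](c1ccccc1)(c1ccccc1)C(C)(C)C | intermediate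
31 | C7,C8-diol (tertiary C8–OH as in the target, primary C7–OH) | CCCC(=O)O[C@@H]1C=C[C@@]([C@H](OC(C)=O)CC/C(C)=C\I)(C)[C@H]([C@H]1C)[C@@H](OC(C)=O)[C@@](O)(CO)[C@@H](C)CO[Si](c1ccccc1)(c1ccccc1)C(C)(C)C | intermediate
32 | C7 aldehyde (α-hydroxy aldehyde on quaternary C8) | CCCC(=O)O[C@@H]1C=C[C@@]([C@H](OC(C)=O)CC/C(C)=C\I)(C)[C@H]([C@H]1C)[C@@H](OC(C)=O)[C@@](O)(C=O)[C@@H](C)CO[Si](c1ccccc1)(c1ccccc1)C(C)(C)C | intermediate
33 | macrocyclic C7 alcohol: ten-membered ring closed, 5Z, C7–OH as needed for the lactone, C19 O-TBDPS | CCCC(=O)O[C@@H]1C=C[C@@]2(C)[C@H]([C@H]1C)[C@@H](OC(C)=O)[C@@](O)([C@@H](O)/C=C(/C)CC[C@H]2OC(C)=O)[C@@H](C)CO[Si](c1ccccc1)(c1ccccc1)C(C)(C)C | intermediate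
34 | C7,C19-diol | CCCC(=O)O[C@@H]1C=C[C@@]2(C)[C@H]([C@H]1C)[C@@H](OC(C)=O)[C@@](O)([C@@H](O)/C=C(/C)CC[C@H]2OC(C)=O)[C@@H](C)CO | intermediate
35 | lactol: C19 hemiacetal closed onto O7 | CCCC(=O)O[C@@H]1C=C[C@@]2(C)[C@H]([C@H]1C)[C@@H](OC(C)=O)[C@@]1(O)[C@H](/C=C(/C)CC[C@H]2OC(C)=O)OC(O)[C@@H]1C | intermediate
36 | CNP0211702.1 | CCCC(=O)O[C@@H]1C=C[C@@]2(C)[C@H]([C@H]1C)[C@@H](OC(C)=O)[C@@]1(O)[C@H](/C=C(/C)CC[C@H]2OC(C)=O)OC(=O)[C@@H]1C | target

Total step count: 25. Longest linear sequence: 20 steps (steps 4 to 13 and 16 to 25, from 6).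

Steps most likely to fail

Step 23. Chelation of chromium by the free C8 hydroxyl, or strain in the ten-membered transition state, may erode or reverse the facial selectivity at C7. The fallback sets out from 32: the cyclisation is run as before and 33 is taken on together with the 7-epi macrocyclic alcohol F1; the mixture is oxidised with Dess–Martin periodinane (NaHCO3, CH2Cl2) to the macrocyclic C7 enone F2, and a chelation-controlled 1,2-reduction with Zn(BH4)2 (Et2O, −40 °C; divalent zinc bridges the C8 hydroxyl and the carbonyl, hydride enters from the C17 side) should return the route at 33. The configuration at C7 is then set by reduction of a ketone and no longer by the carbon–carbon bond formation.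

Step 3. The β,β-disubstituted enal may bind the chiral boron cation too loosely, so that the cycloaddition proceeds with poor discrimination of the two enal faces. The fallback sets out from 2 and 4: an achiral promoter (Me2AlCl, CH2Cl2, −78 °C) gives 5 as a racemate, that is, together with the enantiomeric cycloadduct F3; the racemate is coupled with enantiopure 11 as in step 8, which should give 12 and the diastereomeric coupling product F4, separable by chromatography, and the route continues from 12. Absolute configuration then comes from the chiral-pool fragment and not from the catalyst.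

Step 19. The rate difference between the three secondary hydroxyls may be too small, so that acylation spreads over C12, C2 and C9. The fallback sets out from 27 and uses the different silyl groups: acetylation (Ac2O, DMAP) gives the C2 monoacetate F5; PPTS in MeOH removes only the TES group to give the C9 alcohol F6; a second acetylation gives the C2,C9-diacetate TBS ether F7; HF·pyridine frees the C12 alcohol F8, and butanoic anhydride with DMAP should then return the route at 30.

Further compounds
F1 | step 23 | 7-epi macrocyclic alcohol | CCCC(=O)O[C@@H]1C=C[C@@]2(C)[C@H]([C@H]1C)[C@@H](OC(C)=O)[C@@](O)([C@H](O)/C=C(/C)CC[C@H]2OC(C)=O)[C@@H](C)CO[Si](c1ccccc1)(c1ccccc1)C(C)(C)C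
F2 | step 23 | macrocyclic C7 enone | CCCC(=O)O[C@@H]1C=C[C@@]2(C)[C@H]([C@H]1C)[C@@H](OC(C)=O)[C@@](O)(C(=O)/C=C(/C)CC[C@H]2OC(C)=O)[C@@H](C)CO[Si](c1ccccc1)(c1ccccc1)C(C)(C)C
F3 | step 3 | enantiomeric cycloadduct | C1=C(O[Si](C)(C)C(C)(C)C)C[C@](C(=O)OCC)(C)[C@@H]([C@@H]1C)C=O
F4 | step 3 | diastereomeric coupling product | C1=C(O[Si](C)(C)C(C)(C)C)C[C@](C(=O)OCC)(C)[C@@H]([C@@H]1C)[C@H](O)C(=C)[C@@H](C)CO[Si](c1ccccc1)(c1ccccc1)C(C)(C)C
F5 | step 19 | C2 monoacetate | CC(C)(C)[Si](C)(C)O[C@@H]1C=C[C@@]([C@H](OC(C)=O)CC/C(C)=C\I)(C)[C@H]([C@H]1C)[C@@H](O[Si](CC)(CC)CC)C(=C)[C@@H](C)CO[Si](c1ccccc1)(c1ccccc1)C(C)(C)C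
F6 | step 19 | C9 alcohol | CC(C)(C)[Si](C)(C)O[C@@H]1C=C[C@@]([C@H](OC(C)=O)CC/C(C)=C\I)(C)[C@H]([C@H]1C)[C@@H](O)C(=C)[C@@H](C)CO[Si](c1ccccc1)(c1ccccc1)C(C)(C)C
F7 | step 19 | C2,C9-diacetate TBS ether | CC(C)(C)[Si](C)(C)O[C@@H]1C=C[C@@]([C@H](OC(C)=O)CC/C(C)=C\I)(C)[C@H]([C@H]1C)[C@@H](OC(C)=O)C(=C)[C@@H](C)CO[Si](c1ccccc1)(c1ccccc1)C(C)(C)C
F8 | step 19 | C12 alcohol | O[C@@H]1C=C[C@@]([C@H](OC(C)=O)CC/C(C)=C\I)(C)[C@H]([C@H]1C)[C@@H](OC(C)=O)C(=C)[C@@H](C)CO[Si](c1ccccc1)(c1ccccc1)C(C)(C)C
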